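**Assumptions (one line each):** The target is the 2,3-trans (2R,3R) dihydroflavonol, as the SMILES encodes. 5,7-Dihydroxychromone, prenyl bromide and 4-bromo-2-methoxyphenol are taken as commercial. Only substrates, building blocks, intermediates and products are numbered; simple reagents are given by name and SMILES.

## Retrosynthetic overview

1. Target ⇐ one fluoride step removing the two aryl TBS ethers (5-O and 4'-O) of the protected dihydroflavonol.
2. C3–OH ⇐ substrate-controlled Rubottom oxidation of a (2S)-flavanone, oxidant anti to the 2-aryl group (gives 2,3-trans).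
3. Key step: C2–aryl bond and C2 stereocentre ⇐ Rh(I)/chiral bisphosphine asymmetric 1,4-addition of an arylboronic acid to a chromone (no chalcone, no oxa-Michael or epoxide ring closure).
4. Chromone ⇐ 5,7-dihydroxychromone by 7-O-prenylation and 5-O-silylation; boronic acid ⇐ 4-bromo-2-methoxyphenol.
5. Ring order: rings A and C are bought intact as the chromone; ring B is attached last as an intact arene; no ring is built.

## Route

Step 1
Reactants: 1 5,7-dihydroxy-4H-chromen-4-one; 2 1-bromo-3-methylbut-2-ene (prenyl bromide)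
Product: 3 5-hydroxy-7-[(3-methylbut-2-en-1-yl)oxy]-4H-chromen-4-one
Conditions: K2CO3 (1.2 equiv), 2 (1.1 equiv), acetone, reflux
Reagents that add atoms: none
Why: Williamson ether synthesis; the 7-OH (vinylogous acid, para to C=O) is far more acidic and nucleophilic than the 5-OH locked in a hydrogen bond to C4=O, so only the 7-O is alkylated.

Step 2
Reactants: 3 5-hydroxy-7-[(3-methylbut-2-en-1-yl)oxy]-4H-chromen-4-one
Product: 4 5-[(tert-butyldimethylsilyl)oxy]-7-[(3-methylbut-2-en-1-yl)oxy]-4H-chromen-4-one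
Conditions: TBSOTf (1.3 equiv), 2,6-lutidine, CH2Cl2, 0 °C → rt
Reagents that add atoms: tert-butyldimethylsilyl trifluoromethanesulfonate, CC(C)(C)[Si](C)(C)OS(=O)(=O)C(F)(F)F
Why: O-silylation with a silyl triflate, reactive enough for the chelated peri-phenol; it masks the acidic OH for the Rh step and leaves with the other silyl group at the end.

Step 3
Reactants: 5 4-bromo-2-methoxyphenol
Product: 6 (4-bromo-2-methoxyphenoxy)(tert-butyl)dimethylsilane
Conditions: TBSCl, imidazole, DMF, rt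
Reagents that add atoms: tert-butyldimethylsilyl chloride, CC(C)(C)[Si](C)(C)Cl
Why: Standard imidazole-promoted phenol silylation (Corey conditions).

Step 4
Reactants: 6 (4-bromo-2-methoxyphenoxy)(tert-butyl)dimethylsilane
Product: 9 {4-[(tert-butyldimethylsilyl)oxy]-3-methoxyphenyl}boronic acid, via aryllithium 7 (not isolated), via lithium aryltriisopropoxyborate 8 (not isolated)
Conditions: n-BuLi, THF, −78 °C; B(OiPr)3, −78 → 0 °C; 1 M HCl to pH 5–6, 0 °C
Reagents that add atoms: triisopropyl borate, CC(C)OB(OC(C)C)OC(C)C; water, O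
Why: Bromine–lithium exchange, electrophilic borylation and mild hydrolysis; the aryl TBS ether survives n-BuLi at −78 °C and a pH 5–6 work-up.

Step 5
Reactants: 4 5-[(tert-butyldimethylsilyl)oxy]-7-[(3-methylbut-2-en-1-yl)oxy]-4H-chromen-4-one; 9 {4-[(tert-butyldimethylsilyl)oxy]-3-methoxyphenyl}boronic acid
Product: 10 (2S)-5-[(tert-butyldimethylsilyl)oxy]-2-{4-[(tert-butyldimethylsilyl)oxy]-3-methoxyphenyl}-7-[(3-methylbut-2-en-1-yl)oxy]-2,3-dihydro-4H-chromen-4-one
Conditions: [RhCl(C2H4)2]2 (2.5 mol %), (S)-MeO-F12-BIPHEP [(S)-2,2'-bis{bis(3,4,5-trifluorophenyl)phosphino}-6,6'-dimethoxybiphenyl] (5.5 mol %), aq KOH (10 mol %), 9 (3 equiv), degassed toluene/H2O 10:1, 30 °C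
Reagents that add atoms: none
Why: Hayashi–Miyaura Rh(I)-catalysed asymmetric 1,4-addition, in which aryl–Rh(bisphosphine) inserts the chromone C2=C3 and water releases the flavanone under near-neutral conditions that avoid retro-oxa-Michael racemisation; C2 is set by the catalyst, the (S)-biaryl bisphosphine being expected (by the model that gives (S)-3-arylcyclohexanones) to give the (2S)-flavanone, which has the spatial arrangement of C2 in the target.

Step 6
Reactants: 10 (2S)-5-[(tert-butyldimethylsilyl)oxy]-2-{4-[(tert-butyldimethylsilyl)oxy]-3-methoxyphenyl}-7-[(3-methylbut-2-en-1-yl)oxy]-2,3-dihydro-4H-chromen-4-one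
Product: 13 (2R,3R)-5-[(tert-butyldimethylsilyl)oxy]-2-{4-[(tert-butyldimethylsilyl)oxy]-3-methoxyphenyl}-3-hydroxy-7-[(3-methylbut-2-en-1-yl)oxy]-2,3-dihydro-4H-chromen-4-one, via TMS enol ether 11 (not isolated), via siloxy epoxide 12 (not isolated)
Conditions: TMSOTf, Et3N, CH2Cl2, −20 → 0 °C, pentane filtration; DMDO (1.05 equiv, titrated), acetone/CH2Cl2, −78 °C; 10% aq citric acid, THF, 0 °C
Reagents that add atoms: dimethyldioxirane, CC1(C)OO1
Why: Rubottom oxidation, in which DMDO at −78 °C epoxidises the very electron-rich aryl silyl enol ether much faster than the prenyl alkene and from the face anti to the C2 aryl group, so that hydrolysis of the siloxy epoxide gives the 2,3-trans α-hydroxy ketone (C3 = R by substrate control, C2 untouched).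

Step 7
Reactants: 13 (2R,3R)-5-[(tert-butyldimethylsilyl)oxy]-2-{4-[(tert-butyldimethylsilyl)oxy]-3-methoxyphenyl}-3-hydroxy-7-[(3-methylbut-2-en-1-yl)oxy]-2,3-dihydro-4H-chromen-4-one
Product: 14 (2R,3R)-3,5-dihydroxy-2-(4-hydroxy-3-methoxyphenyl)-7-[(3-methylbut-2-en-1-yl)oxy]-2,3-dihydro-4H-chromen-4-one
Conditions: TBAF/AcOH (1:1, 2.5 equiv), THF, 0 °C, argon; pH 5 work-up
Reagents that add atoms: none
Why: Fluoride desilylation of both aryl silyl ethers, buffered with AcOH so that the base-sensitive dihydroflavonol (C2/C3 epimerisation, air oxidation to the flavonol) and the acid-sensitive prenyl ether are both left intact.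

## Compound list

1 | 5,7-dihydroxy-4H-chromen-4-one | O=c1ccoc2cc(O)cc(O)c12 | starting material
2 | 1-bromo-3-methylbut-2-ene (prenyl bromide) | CC(C)=CCBr | starting material
3 | 5-hydroxy-7-[(3-methylbut-2-en-1-yl)oxy]-4H-chromen-4-one | CC(C)=CCOc1cc(O)c2c(c1)occc2=O | intermediate
4 | 5-[(tert-butyldimethylsilyl)oxy]-7-[(3-methylbut-2-en-1-yl)oxy]-4H-chromen-4-one | CC(C)=CCOc1cc(O[Si](C)(C)C(C)(C)C)c2c(c1)occc2=O | intermediate
5 | 4-bromo-2-methoxyphenol | COc1cc(Br)ccc1O | starting material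
6 | (4-bromo-2-methoxyphenoxy)(tert-butyl)dimethylsilane | COc1cc(Br)ccc1O[Si](C)(C)C(C)(C)C | intermediate
7 | {4-[(tert-butyldimethylsilyl)oxy]-3-methoxyphenyl}lithium | [Li]c1ccc(O[Si](C)(C)C(C)(C)C)c(OC)c1 | intermediate (not isolated)
8 | lithium {4-[(tert-butyldimethylsilyl)oxy]-3-methoxyphenyl}tri(propan-2-yloxy)borate | [Li+].CC(C)O[B-](OC(C)C)(OC(C)C)c1ccc(O[Si](C)(C)C(C)(C)C)c(OC)c1 | intermediate (not isolated)
9 | {4-[(tert-butyldimethylsilyl)oxy]-3-methoxyphenyl}boronic acid | COc1cc(B(O)O)ccc1O[Si](C)(C)C(C)(C)C | intermediate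
10 | (2S)-5-[(tert-butyldimethylsilyl)oxy]-2-{4-[(tert-butyldimethylsilyl)oxy]-3-methoxyphenyl}-7-[(3-methylbut-2-en-1-yl)oxy]-2,3-dihydro-4H-chromen-4-one | COc1cc([C@H]2Oc3cc(OCC=C(C)C)cc(O[Si](C)(C)C(C)(C)C)c3C(=O)C2)ccc1O[Si](C)(C)C(C)(C)C | intermediate
11 | (2S)-5-[(tert-butyldimethylsilyl)oxy]-2-{4-[(tert-butyldimethylsilyl)oxy]-3-methoxyphenyl}-7-[(3-methylbut-2-en-1-yl)oxy]-4-[(trimethylsilyl)oxy]-2H-chromene | COc1cc([C@H]2Oc3cc(OCC=C(C)C)cc(O[Si](C)(C)C(C)(C)C)c3C(O[Si](C)(C)C)=C2)ccc1O[Si](C)(C)C(C)(C)C | intermediate (not isolated)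
12 | (2R,3R,4R)-3,4-epoxy-4-[(trimethylsilyl)oxy] derivative of 11 (flavan numbering; epoxide oxygen anti to the 2-aryl group) | COc1cc([C@H]2Oc3cc(OCC=C(C)C)cc(O[Si](C)(C)C(C)(C)C)c3[C@]4(O[Si](C)(C)C)O[C@H]24)ccc1O[Si](C)(C)C(C)(C)C | intermediate (not isolated)
13 | (2R,3R)-5-[(tert-butyldimethylsilyl)oxy]-2-{4-[(tert-butyldimethylsilyl)oxy]-3-methoxyphenyl}-3-hydroxy-7-[(3-methylbut-2-en-1-yl)oxy]-2,3-dihydro-4H-chromen-4-one | COc1cc([C@H]2Oc3cc(OCC=C(C)C)cc(O[Si](C)(C)C(C)(C)C)c3C(=O)[C@@H]2O)ccc1O[Si](C)(C)C(C)(C)C | intermediate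
14 | (2R,3R)-3,5-dihydroxy-2-(4-hydroxy-3-methoxyphenyl)-7-[(3-methylbut-2-en-1-yl)oxy]-2,3-dihydro-4H-chromen-4-one | COc1cc([C@H]2Oc3cc(OCC=C(C)C)cc(O)c3C(=O)[C@@H]2O)ccc1O | target

## Step count and risks

Total steps: 7. Longest linear sequence: 5 (steps 1, 2, 5, 6, 7; the boronic acid branch, steps 3, 4, 5, 6, 7, is also 5).

**Step 5 (most at risk).** The chromone is electron-rich and a weak acceptor, boronic acid 9 can protodeboronate, and the sense and level of induction on this exact substrate are untested. If only the sense is wrong, the (R)-ligand is used. If the reaction itself fails, the fallback abandons the arylation for the chalcone epoxide approach; it sets out from 2 and returns at 14. Compound 2 O-alkylates commercial 2',4',6'-trihydroxyacetophenone (K2CO3, acetone) at the free para OH to give 1-{2,6-dihydroxy-4-[(3-methylbut-2-en-1-yl)oxy]phenyl}ethan-1-one F1. MOMCl/NaH in DMF gives 1-{2,6-bis(methoxymethoxy)-4-[(3-methylbut-2-en-1-yl)oxy]phenyl}ethan-1-one F2. Claisen–Schmidt condensation (KOH, EtOH) of F2 with 3-methoxy-4-(methoxymethoxy)benzaldehyde F3 (from vanillin, MOMCl, iPr2NEt) gives (E)-1-{2,6-bis(methoxymethoxy)-4-[(3-methylbut-2-en-1-yl)oxy]phenyl}-3-[3-methoxy-4-(methoxymethoxy)phenyl]prop-2-en-1-one F4. Juliá–Colonna epoxidation (poly-L-leucine, urea·H2O2, DBU, THF) is nucleophilic, so it leaves the prenyl alkene alone, and gives the (2R,3S)-epoxy ketone {2,6-bis(methoxymethoxy)-4-[(3-methylbut-2-en-1-yl)oxy]phenyl}{(2R,3S)-3-[3-methoxy-4-(methoxymethoxy)phenyl]oxiran-2-yl}methanone F5. Dilute HCl in MeOH/THF (rt to 40 °C, monitored to spare the prenyl ether) then removes the MOM groups, and the freed 2'-OH opens the epoxide at the benzylic carbon with inversion (6-exo-tet). The α-carbon keeps its configuration, so the product is the 2,3-trans (2R,3R) compound 14.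

**Step 6.** DMDO may also attack the prenyl alkene, and trans selectivity could be incomplete. The fallback introduces the prenyl group only after the oxidation; it sets out from 1 and returns at 14. Compound 1 is benzylated (BnBr, K2CO3, DMF, 80 °C) to 5,7-bis(benzyloxy)-4H-chromen-4-one F6. The Rh-catalysed 1,4-addition of step 5, run with commercial [4-(benzyloxy)-3-methoxyphenyl]boronic acid, gives (2S)-5,7-bis(benzyloxy)-2-[4-(benzyloxy)-3-methoxyphenyl]-2,3-dihydro-4H-chromen-4-one F7. With no alkene present the Rubottom oxidation can be driven with excess oxidant: TMSOTf/Et3N gives (2S)-5,7-bis(benzyloxy)-2-[4-(benzyloxy)-3-methoxyphenyl]-4-[(trimethylsilyl)oxy]-2H-chromene F8, mCPBA/NaHCO3 gives its (2R,3R,4R)-3,4-epoxide F9, and acid work-up gives (2R,3R)-5,7-bis(benzyloxy)-2-[4-(benzyloxy)-3-methoxyphenyl]-3-hydroxy-2,3-dihydro-4H-chromen-4-one F10. Hydrogenolysis (H2, Pd/C, EtOAc/MeOH) gives (2R,3R)-3,5,7-trihydroxy-2-(4-hydroxy-3-methoxyphenyl)-2,3-dihydro-4H-chromen-4-one F11. This is alkylated with 2 (1.05 equiv, K2CO3 1.05 equiv, acetone/DMF, rt, argon) at the most acidic 7-OH to give 14; the weak point of this fallback is selectivity against the 4'-OH and base sensitivity in that last step.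

**Step 2.** The peri silyl ether of 4 may be too labile to purify or may hydrolyse in the aqueous Rh step. The fallback runs the key C–C bond formation before the protection; it sets out from 3 and returns at 10. Compound 3 is used unprotected in the Rh-catalysed addition with 9; the hydrogen-bonded 5-OH activates C4=O and stays protonated in the near-neutral medium. This gives (2S)-2-{4-[(tert-butyldimethylsilyl)oxy]-3-methoxyphenyl}-5-hydroxy-7-[(3-methylbut-2-en-1-yl)oxy]-2,3-dihydro-4H-chromen-4-one F12. Its 5-OH is silylated (TBSOTf, 2,6-lutidine, CH2Cl2, 0 °C) under anhydrous conditions just before the Rubottom sequence, which gives 10.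

## Further compounds

F1 | step 5 | 1-{2,6-dihydroxy-4-[(3-methylbut-2-en-1-yl)oxy]phenyl}ethan-1-one | CC(=O)c1c(O)cc(OCC=C(C)C)cc1O
F2 | step 5 | 1-{2,6-bis(methoxymethoxy)-4-[(3-methylbut-2-en-1-yl)oxy]phenyl}ethan-1-one | CC(=O)c1c(OCOC)cc(OCC=C(C)C)cc1OCOC
F3 | step 5 | 3-methoxy-4-(methoxymethoxy)benzaldehyde | COCOc1ccc(C=O)cc1OC
F4 | step 5 | (E)-1-{2,6-bis(methoxymethoxy)-4-[(3-methylbut-2-en-1-yl)oxy]phenyl}-3-[3-methoxy-4-(methoxymethoxy)phenyl]prop-2-en-1-one | COCOc1ccc(/C=C/C(=O)c2c(OCOC)cc(OCC=C(C)C)cc2OCOC)cc1OC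
F5 | step 5 | {2,6-bis(methoxymethoxy)-4-[(3-methylbut-2-en-1-yl)oxy]phenyl}{(2R,3S)-3-[3-methoxy-4-(methoxymethoxy)phenyl]oxiran-2-yl}methanone | O=C(c3c(OCOC)cc(OCC=C(C)C)cc3OCOC)[C@@H]1O[C@H]1c2ccc(OCOC)c(OC)c2
F6 | step 6 | 5,7-bis(benzyloxy)-4H-chromen-4-one | O=c1ccoc2cc(OCc3ccccc3)cc(OCc3ccccc3)c12
F7 | step 6 | (2S)-5,7-bis(benzyloxy)-2-[4-(benzyloxy)-3-methoxyphenyl]-2,3-dihydro-4H-chromen-4-one | COc1cc([C@H]2Oc3cc(OCc4ccccc4)cc(OCc4ccccc4)c3C(=O)C2)ccc1OCc1ccccc1
F8 | step 6 | (2S)-5,7-bis(benzyloxy)-2-[4-(benzyloxy)-3-methoxyphenyl]-4-[(trimethylsilyl)oxy]-2H-chromene | COc1cc([C@H]2Oc3cc(OCc4ccccc4)cc(OCc4ccccc4)c3C(O[Si](C)(C)C)=C2)ccc1OCc1ccccc1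
F9 | step 6 | (2R,3R,4R)-3,4-epoxide of F8 (flavan numbering; epoxide oxygen anti to the 2-aryl group) | COc1cc([C@H]2Oc3cc(OCc4ccccc4)cc(OCc4ccccc4)c3[C@]5(O[Si](C)(C)C)O[C@H]25)ccc1OCc1ccccc1
F10 | step 6 | (2R,3R)-5,7-bis(benzyloxy)-2-[4-(benzyloxy)-3-methoxyphenyl]-3-hydroxy-2,3-dihydro-4H-chromen-4-one | COc1cc([C@H]2Oc3cc(OCc4ccccc4)cc(OCc4ccccc4)c3C(=O)[C@@H]2O)ccc1OCc1ccccc1
F11 | step 6 | (2R,3R)-3,5,7-trihydroxy-2-(4-hydroxy-3-methoxyphenyl)-2,3-dihydro-4H-chromen-4-one | COc1cc([C@H]2Oc3cc(O)cc(O)c3C(=O)[C@@H]2O)ccc1O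
F12 | step 2 | (2S)-2-{4-[(tert-butyldimethylsilyl)oxy]-3-methoxyphenyl}-5-hydroxy-7-[(3-methylbut-2-en-1-yl)oxy]-2,3-dihydro-4H-chromen-4-one | COc1cc([C@H]2Oc3cc(OCC=C(C)C)cc(O)c3C(=O)C2)ccc1O[Si](C)(C)C(C)(C)C
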